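All runs are simulated with constants of no real substance, and the scatter is random.

Slowness is what we cannot see here. The earliest reading of the earlier runs, in maple at 3.00 h, already stands on the plateau, so the tables show where each run ended up but not the time course that led there.

| setting | maple | ash | cedar | flask |
|---|---|---|---|---|
| substrate | 0.35 M | 0.55 M | 0.25 M | 0.25 M |
| partner | 1 equiv | 1 equiv | 1 equiv | 1.00 equiv |
| precatalyst | 15 mol% | 15 mol% | 7.5 mol% | 15 mol% |
| remark | run made earlier | run made earlier | run made earlier |  |
| time |  |  |  | 30 h |

| run | time / h | target / % | isomer of the product / % |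
|---|---|---|---|
| maple | 3.00 | 34.4 | 14.4 |
| maple | 6.00 | 34.0 | 13.5 |
| maple | 15.0 | 34.3 | 14.1 |
| maple | 40.0 | 34.0 | 14.3 |
| ash | 5.00 | 34.0 | 13.9 |
| ash | 12.0 | 34.5 | 14.2 |
| ash | 25.0 | 34.4 | 14.0 |
| ash | 40.0 | 33.8 | 14.0 |
| cedar | 5.00 | 28.4 | 11.5 |
| cedar | 12.0 | 28.1 | 11.3 |
| cedar | 25.0 | 28.2 | 11.5 |
| cedar | 40.0 | 28.3 | 11.2 |

(readings scatter by 0.3 percentage points)

1. ratio of target to isomer of the product at 12 min
2. ratio of target to isomer of the product at 30 h

- the earlier runs were read with a standard deviation of 0.3 percentage points

Two views share these readings. Define the rest ratio Q as target over isomer of the product, pooled over the last readings of maple, ash and cedar: 2.43.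

The forecast gives 2.45 at 12 min (range 2.2 to 2.7) and 2.45 at 30 h (range 2.36 to 2.54), and it reads the steady ratio as “parallel kinetic formation at a fixed selectivity, without later isomerisation”.

My own reading differs, and I get there by counting turnovers. Let N be target plus isomer of the product made per catalyst charged. Maple gives N = 3.22 and cedar gives 5.27, so cedar's catalyst turned over more. Cedar's yield also differs, yet its ratio stays near Q. I take that indifference as the mark of an equilibrium between target and isomer of the product. I therefore agree at 30 h and expect Q there. At 12 min I part from the forecast: I expect a ratio above Q, though the readings cannot say by how much.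

The flask gives 34.8 at 12 min and 2.43 at 30 h, so the early forecast is low by a factor of 14.2.

    partner + precatalyst → free catalyst + spent reagent (k = 0.0538 L mol⁻¹ min⁻¹)
    target + free catalyst ⇌ isomer of the product + free catalyst, rate k2*[free catalyst]*[target] forward; the back reaction follows from the equilibrium constant (K = 0.411, k = 2.66 L mol⁻¹ min⁻¹)
    substrate + open intermediate → side product (k = 0.516 L mol⁻¹ min⁻¹)
    partner + catalyst intermediate → free catalyst + target (k = 5.80 L mol⁻¹ min⁻¹)
    free catalyst + open intermediate ⇌ catalyst intermediate (K = 6.40 L mol⁻¹, k = 5.86 L mol⁻¹ min⁻¹)
    substrate + free catalyst → free catalyst + open intermediate (k = 13.7 L mol⁻¹ min⁻¹)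

Over the run to 30 h, the flask's backward turnover from isomer of the product to target is 99.8% of the forward one, which is thermodynamic control, whereas at 12 min the flask's ratio stands at 14.3 times Q, which is kinetic control. The forecast's fixed ratio holds for this flask from 3.00 h on, when it already has 34.0% target and 14.0% isomer of the product. At 30 h, the flask's 34.0% target divided by Q gives 14.0% isomer of the product, and it holds 14.0%. With 4.00 equiv of partner, the neighbour's 46.4% target divided by Q gives 19.1%, and that flask holds 19.1%.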